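I started from late times, when the catalyst has to find what is left, so I counted the fraction left and not the product made.

all flasks: substrate 10 mM; free catalyst 2.0 mM

| flask | reagent | remark | time |
|---|---|---|---|
| south-east | 10.0 mM | one stirred flow tank at steady state, fed with the mixture as stated, mean residence time 50 s |  |
| north | 10.0 mM | a single well-mixed tank run continuously and read at steady state, 150 s in it on average |  |
| east | 10.0 mM | a closed flask charged with all of it at once and left for 50 s | 50 s |
| south | 10.0 mM (fed, over 50.0 s) | all but reagent at the start; reagent goes in evenly over 50.0 s, the run ends at 50 s | 50 s |

    catalyst intermediate B → free catalyst + product (k1 = 0.203 s⁻¹)
    reagent + free catalyst ⇌ catalyst intermediate A (K2 = 382 M⁻¹, k2 = 58.2 M⁻¹ s⁻¹)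
    substrate + catalyst intermediate A → catalyst intermediate B (k3 = 74.5 M⁻¹ s⁻¹)

- the set-up with the highest amount of product at the outlet or at the end, in percent of the substrate put in ("none" if the first two lie within 2 percentage points) (south-east / north / east / south / none)
- amount of product at the outlet or at the end, in percent of the substrate put in, south-east
- amount of product at the outlet or at the end, in percent of the substrate put in, north
- amount of product at the outlet or at the end, in percent of the substrate put in, east
- amount of product at the outlet or at the end, in percent of the substrate put in, south

- the stated concentrations are those of everything mixed, before any reaction; amounts are the same in each set-up
- the feed brings no volume worth counting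
- run time (east): 50 s

One round of the catalyst is a chain of waits, and waits add. Release of product from catalyst intermediate B takes 4.93 s. At the charge, catalyst intermediate A waits 1.34 s for substrate and free catalyst waits 1.72 s for reagent. But catalyst intermediate A also falls back at 0.152 s⁻¹, so capture must be repeated, and that stretches the reagent wait by a factor of 1.20 at the charge. The waits add to 8.34 s, and this sum is the turnover time. Substrate and reagent are charged equally, so I gave them one fraction left. Both capture waits grow as its inverse, and the returns as its square. Each catalyst owes 5.00 rounds.

For the east flask I asked when 20.0% would be left. With release by itself that takes 19.7 s. The wait for substrate brings it to 30.5 s, the wait for reagent to 44.3 s, and the returns to 51.4 s. There the turnover time is 29.0 s. Working back to 50 s gives 20.9% left. I reckoned that catalyst intermediate B holds 3.58% of the substrate in east, so I committed to 75.5% of product there.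

In the north tank, conversion is the mean residence time over 5.00 turnover times. Trying 16.7% left gave a turnover time of 35.9 s and 83.5% converted, close to the 83.3% that this fraction requires. Taking off catalyst intermediate B left 80.6%, more than east, so I chose north of the two. South-east and south I did not reckon.

The forecast named north and gave 56.3% for south-east, 78.7% for north, 71% for east, as a “quasi-steady estimate after an initial burst into B”, and 51% for south, lower than mine on east and on north.

The simulation gave 56.3% for south-east, 78.7% for north, 73.9% for east and 50.1% for south, with north highest.

In east at 50.0 s, with 22.1% of the substrate and 18.1% of the reagent left, capture with its returns takes 18.3 s against 4.93 s for release. The turnover time there is 29.3 s, and free catalyst, the resting state, stands at 60.0% of the catalyst. South ends with a turnover time of 14.5 s. A neighbour of south with 6.0 mM of substrate ends with 24.9% of that substrate and 47% of the reagent left, which gives a longer turnover time than south, 22.5 s, and that neighbour ends with product at 67.5% of its substrate.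

The constants used here were set for the occasion; the result is computed.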